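**Retrosynthetic overview**
Numbering: five-membered ring C1(OAc)–C2–C3(OH, iPr)–C4(H)–C10(Me); seven-membered ring C4–C5(O-aroyl)–C6–C7(Me)=C8–C9–C10. The route rests on the fully substituted carbinol C3 lying 1,5 to the C1 carbonyl carbon through C2, so C2–C3 is made last by insertion of a C10-bound acyl carbene into the C3–H bond of a secondary silyl ether, with retention.
Diazoketone ⇐ methyl ketone (diazo transfer) ⇐ cycloheptene by ring-closing metathesis at C7=C8 ⇐ C5 carbinol by methallylation of a C5 aldehyde.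
Keto aldehyde ⇐ α-allyl-α-methyl γ-lactone (C1 carbonyl, C5 in the ring) by MeLi opening and oxidation; C10 is set by methylating the lactone enolate anti to the C4 side chain; C3 and C4 come from a D-proline anti-aldol of methyl 4-oxobutanoate with 2-methylpropanal.
Ring order: temporary γ-lactone (steps 1–4, opened in step 5) → seven-membered ring (step 10) → five-membered ring (step 12); then C3-OH-directed C1 reduction, acetylation and release of the phenol.

Key step: step 12

Remark: the γ-hydroxy ketones 9 and 11 are written open-chain; each may equilibrate with a five-membered cyclic hemiketal, which reacts on through the open form.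

**Step 1**
Reactants: 1 2-methylpropanal; 2 methyl 4-oxobutanoate
Product: 5 (4S)-4-[(1R)-1-hydroxy-2-methylpropyl]oxolan-2-one, via aldol aldehyde 3 (not isolated), via diol ester 4 (not isolated)
Conditions: D-proline (20 mol%), DMF, 4 °C, slow addition of 2 to excess 1; then NaBH4, MeOH, 0 °C; 1 M HCl work-up
Reagents that add atoms: none
Why: Proline-catalysed direct cross-aldol reaction (enamine of 2 adding to the non-self-condensing acceptor 1 through the Houk–List transition state) should give the anti aldol 3 with the C4 and C3 configurations of the target from D-proline, and borohydride reduction of the formyl group followed by lactonisation of the primary alcohol onto the ester traps it as 5 before it can epimerise.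

**Step 2**
Reactants: 5 (4S)-4-[(1R)-1-hydroxy-2-methylpropyl]oxolan-2-one
Product: 6 (4S)-4-[(1R)-2-methyl-1-(triethylsilyloxy)propyl]oxolan-2-one
Conditions: Et3SiOTf, 2,6-lutidine, CH2Cl2, −78 → 0 °C
Reagents that add atoms: triethylsilyl trifluoromethanesulfonate, CC[Si](CC)(CC)OS(=O)(=O)C(F)(F)F
Why: Silylation of the hindered secondary alcohol with a silyl triflate installs at once the C3 triethylsilyl ether that later activates the C3–H bond.

**Step 3**
Reactants: 6 (4S)-4-[(1R)-2-methyl-1-(triethylsilyloxy)propyl]oxolan-2-one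
Product: 7 (3S,4S)-3-allyl-4-[(1R)-2-methyl-1-(triethylsilyloxy)propyl]oxolan-2-one
Conditions: LiN(iPr)2, THF, −78 °C; allyl bromide, −78 → −40 °C
Reagents that add atoms: allyl bromide, C=CCBr
Why: Lactone enolate alkylation should give mainly the 3,4-trans product, and the configuration at this carbon is of no consequence because it is made planar again in step 4.

**Step 4**
Reactants: 7 (3S,4S)-3-allyl-4-[(1R)-2-methyl-1-(triethylsilyloxy)propyl]oxolan-2-one
Product: 8 (3R,4S)-3-allyl-3-methyl-4-[(1R)-2-methyl-1-(triethylsilyloxy)propyl]oxolan-2-one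
Conditions: LiN(iPr)2, THF/DMPU, −78 °C; MeI, −78 → −20 °C
Reagents that add atoms: iodomethane, CI
Why: Second enolate alkylation, in which the planar lithium enolate is methylated on the face anti to the bulky C4 side chain, so that methyl ends trans and allyl cis to that side chain and the quaternary centre C10 is set; this is why allyl is introduced first.

**Step 5**
Reactants: 8 (3R,4S)-3-allyl-3-methyl-4-[(1R)-2-methyl-1-(triethylsilyloxy)propyl]oxolan-2-one
Product: 9 (3R,4S,5R)-3-allyl-4-(hydroxymethyl)-3,6-dimethyl-5-(triethylsilyloxy)heptan-2-one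
Conditions: MeLi (1.2 equiv), THF, −78 °C; sat. aq. NH4Cl
Reagents that add atoms: methyllithium, [Li]C
Why: Mono-addition of an organolithium to a γ-lactone, in which the lithium hemiketal is stable at −78 °C and the lactone has no α-hydrogen to lose, turns the C1 carbonyl into the methyl ketone that carries C2 and frees the C5 primary alcohol.

**Step 6**
Reactants: 9 (3R,4S,5R)-3-allyl-4-(hydroxymethyl)-3,6-dimethyl-5-(triethylsilyloxy)heptan-2-one
Product: 10 (2R,3R)-3-acetyl-3-methyl-2-[(1R)-2-methyl-1-(triethylsilyloxy)propyl]hex-5-enal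
Conditions: Dess–Martin periodinane, CH2Cl2, 0 °C → rt
Reagents that add atoms: none
Why: Dess–Martin oxidation of the primary alcohol in the open hydroxy ketone form gives the γ-keto aldehyde under non-basic conditions, so neither epimerisation at C4 nor intramolecular aldol condensation should occur.

**Step 7**
Reactants: 10 (2R,3R)-3-acetyl-3-methyl-2-[(1R)-2-methyl-1-(triethylsilyloxy)propyl]hex-5-enal
Product: 11 (3R,4S,5S)-3-allyl-5-hydroxy-3,7-dimethyl-4-[(1R)-2-methyl-1-(triethylsilyloxy)propyl]oct-7-en-2-one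
Conditions: (−)-Ipc2BOMe, 2-methylallylmagnesium chloride, Et2O, −78 °C → rt; then 10, Et2O, −78 °C; H2O2, pH 7 phosphate buffer, MeOH, 0 °C
Reagents that add atoms: 2-methylallylmagnesium chloride, CC(=C)C[Mg]Cl, delivered through (−)-B-(2-methylallyl)diisopinocampheylborane, CC(=C)CB([C@H]1[C@H](C)[C@H]2C[C@@H](C1)C2(C)C)[C@H]1[C@H](C)[C@H]2C[C@@H](C1)C2(C)C
Why: Brown asymmetric allylboration adds only to the aldehyde (the hindered methyl ketone is inert at −78 °C) through a chair transition state on the Si face of C5, the face that Felkin–Anh addition anti to the quaternary C10 group also prefers, which should give the 5S carbinol.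

**Step 8**
Reactants: 12 4-hydroxybenzoic acid
Product: 14 4-(tert-butyldimethylsilyloxy)benzoic acid, via silyl ester 13 (not isolated)
Conditions: tBuMe2SiCl (2.2 equiv), imidazole, DMF, rt; then AcOH/THF/H2O, rt
Reagents that add atoms: tert-butyldimethylsilyl chloride, CC(C)(C)[Si](C)(C)Cl
Why: Bis-silylation followed by selective hydrolysis of the far more labile silyl ester leaves the phenol protected as its aryl silyl ether.

**Step 9**
Reactants: 11 (3R,4S,5S)-3-allyl-5-hydroxy-3,7-dimethyl-4-[(1R)-2-methyl-1-(triethylsilyloxy)propyl]oct-7-en-2-one; 14 4-(tert-butyldimethylsilyloxy)benzoic acid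
Product: 16 (4S,5S,6R)-6-acetyl-2,6-dimethyl-5-[(1R)-2-methyl-1-(triethylsilyloxy)propyl]nona-1,8-dien-4-yl 4-(tert-butyldimethylsilyloxy)benzoate, via acid chloride 15 (not isolated)
Conditions: 14, (COCl)2, DMF (cat.), CH2Cl2, 0 °C → rt, evaporate; then 11, Et3N, DMAP, CH2Cl2, rt → 40 °C
Reagents that add atoms: none
Why: DMAP-catalysed acylation with the acid chloride esterifies the hindered C5 alcohol without touching its configuration and puts in place the ester that shields C5 in the key step.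

**Step 10**
Reactants: 16 (4S,5S,6R)-6-acetyl-2,6-dimethyl-5-[(1R)-2-methyl-1-(triethylsilyloxy)propyl]nona-1,8-dien-4-yl 4-(tert-butyldimethylsilyloxy)benzoate
Product: 17 (1S,6R,7S)-6-acetyl-3,6-dimethyl-7-[(1R)-2-methyl-1-(triethylsilyloxy)propyl]cyclohept-3-en-1-yl 4-(tert-butyldimethylsilyloxy)benzoate
Conditions: second-generation Grubbs catalyst RuCl2(=CHPh)(PCy3)(H2IMes) (5 mol%), CH2Cl2 (2 mM), 40 °C
Reagents that add atoms: none
Why: Ring-closing metathesis of the allyl group on C10 with the 1,1-disubstituted methallyl alkene forms the trisubstituted C7=C8 bond and the seven-membered ring, helped by the three contiguous branched carbons, and creates no stereocentre.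

**Step 11**
Reactants: 17 (1S,6R,7S)-6-acetyl-3,6-dimethyl-7-[(1R)-2-methyl-1-(triethylsilyloxy)propyl]cyclohept-3-en-1-yl 4-(tert-butyldimethylsilyloxy)benzoate
Product: 19 (1S,6R,7S)-6-(2-diazoacetyl)-3,6-dimethyl-7-[(1R)-2-methyl-1-(triethylsilyloxy)propyl]cyclohept-3-en-1-yl 4-(tert-butyldimethylsilyloxy)benzoate, via trifluoroacetyl ketone 18 (not isolated)
Conditions: LiN(SiMe3)2, THF, −78 °C; CF3CO2CH2CF3, −78 °C; 1 M HCl work-up; then MeSO2N3, Et3N, H2O, MeCN, rt
Reagents that add atoms: methanesulfonyl azide, CS(=O)(=O)N=[N+]=[N-]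
Why: Detrifluoroacetylative diazo transfer (Claisen trifluoroacetylation of the only enolisable position, the acetyl methyl group, then Regitz-type transfer with loss of the trifluoroacetyl group) makes the diazomethyl ketone without any ester hydrolysis or acid chloride next to the aryl ester.

**Step 12**
Reactants: 19 (1S,6R,7S)-6-(2-diazoacetyl)-3,6-dimethyl-7-[(1R)-2-methyl-1-(triethylsilyloxy)propyl]cyclohept-3-en-1-yl 4-(tert-butyldimethylsilyloxy)benzoate
Product: 20 (3R,3aS,4S,8aR)-6,8a-dimethyl-1-oxo-3-(propan-2-yl)-3-(triethylsilyloxy)-1,2,3,3a,4,5,8,8a-octahydroazulen-4-yl 4-(tert-butyldimethylsilyloxy)benzoate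
Conditions: Rh2(OAc)4 (1 mol%), CH2Cl2, rt, slow addition of 19 at high dilution
Reagents that add atoms: none
Why: Rh2(OAc)4 takes nitrogen from the diazoketone and forms an electrophilic rhodium carbene at C2, which inserts into the C3–H bond in a concerted, three-centre, hydride-transfer-like event, the closest known reaction type being the Rh2(OAc)4-catalysed intramolecular 1,5 C–H insertion of α-diazo ketones to cyclopentanones. The cyclopentanone ring C1–C2–C3–C4–C10 closes in the 1,5-insertion mode through a six-membered chair-like transition state that includes rhodium, and it is trans-fused without any new ring-fusion centre because the C10 acyl group and the C4 side chain are already trans (both pseudo-equatorial) on the cycloheptene. The only new stereocentre is the fully substituted C3, and it is controlled by retention at the inserting C–H bond, so the 1R carbinol centre from step 1 becomes 3R. The step needs C3–H insertion over every other carbene outlet: C3–H is the 1,5 methine made hydridic by the silyloxy group, C5–H is also 1,5 but points to the ring face opposite the carbene and carries the electron-poor aroyloxy group, the isopropyl methine is 1,6 and the C9 and methyl hydrogens are 1,4. Addition to the C7=C8 double bond would need the C10 acyl group pseudo-axial, which forces the trans C4 side chain axial and sets the acyl group against the cis C5 ester, and oxonium ylide formation is held back by the bulk of the triethylsilyl group. Slow addition at high dilution keeps carbene dimerisation down.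

**Step 13**
Reactants: 20 (3R,3aS,4S,8aR)-6,8a-dimethyl-1-oxo-3-(propan-2-yl)-3-(triethylsilyloxy)-1,2,3,3a,4,5,8,8a-octahydroazulen-4-yl 4-(tert-butyldimethylsilyloxy)benzoate
Product: 21 (3R,3aS,4S,8aR)-3-hydroxy-6,8a-dimethyl-1-oxo-3-(propan-2-yl)-1,2,3,3a,4,5,8,8a-octahydroazulen-4-yl 4-(tert-butyldimethylsilyloxy)benzoate
Conditions: camphorsulfonic acid (10 mol%), MeOH/CH2Cl2, 0 °C
Reagents that add atoms: none
Why: Acid-catalysed methanolysis cleaves the alkyl triethylsilyl ether, whereas the aryl silyl ether, which is labile to base and fluoride but not to mild acid, should stay on the phenol.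

**Step 14**
Reactants: 21 (3R,3aS,4S,8aR)-3-hydroxy-6,8a-dimethyl-1-oxo-3-(propan-2-yl)-1,2,3,3a,4,5,8,8a-octahydroazulen-4-yl 4-(tert-butyldimethylsilyloxy)benzoate
Product: 22 (1S,3R,3aS,4S,8aR)-1,3-dihydroxy-6,8a-dimethyl-3-(propan-2-yl)-1,2,3,3a,4,5,8,8a-octahydroazulen-4-yl 4-(tert-butyldimethylsilyloxy)benzoate
Conditions: Me4NBH(OAc)3, MeCN/AcOH, −20 °C
Reagents that add atoms: none
Why: Evans–Saksena hydroxyl-directed reduction, in which the C3 hydroxyl exchanges onto boron and delivers hydride to the C1 carbonyl on its own face, should give the 1,3-anti diol, that is the 1S alcohol trans to the C3 hydroxyl.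

**Step 15**
Reactants: 22 (1S,3R,3aS,4S,8aR)-1,3-dihydroxy-6,8a-dimethyl-3-(propan-2-yl)-1,2,3,3a,4,5,8,8a-octahydroazulen-4-yl 4-(tert-butyldimethylsilyloxy)benzoate
Product: 23 (1S,3R,3aS,4S,8aR)-1-acetoxy-3-hydroxy-6,8a-dimethyl-3-(propan-2-yl)-1,2,3,3a,4,5,8,8a-octahydroazulen-4-yl 4-(tert-butyldimethylsilyloxy)benzoate
Conditions: Ac2O, pyridine, DMAP (cat.), CH2Cl2, 0 °C → rt
Reagents that add atoms: acetic anhydride, CC(=O)OC(C)=O
Why: DMAP-catalysed acetylation takes the secondary C1 alcohol and leaves the tertiary C3 alcohol, which is far slower to acylate, untouched.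

**Step 16**
Reactants: 23 (1S,3R,3aS,4S,8aR)-1-acetoxy-3-hydroxy-6,8a-dimethyl-3-(propan-2-yl)-1,2,3,3a,4,5,8,8a-octahydroazulen-4-yl 4-(tert-butyldimethylsilyloxy)benzoate
Product: 24 (1S,3R,3aS,4S,8aR)-1-acetoxy-3-hydroxy-6,8a-dimethyl-3-(propan-2-yl)-1,2,3,3a,4,5,8,8a-octahydroazulen-4-yl 4-hydroxybenzoate (CNP0275279.1)
Conditions: Bu4NF, AcOH, THF, 0 °C
Reagents that add atoms: none
Why: Fluoride-mediated cleavage of the aryl silyl ether, buffered with acetic acid so that neither the acetate nor the benzoate is cleaved or migrates, releases the phenol and gives the target.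

**Compound list**
1 | 2-methylpropanal | CC(C)C=O | starting material
2 | methyl 4-oxobutanoate | COC(=O)CCC=O | starting material
3 | methyl (3R,4R)-3-formyl-4-hydroxy-5-methylhexanoate | COC(=O)C[C@@H](C=O)[C@H](O)C(C)C | intermediate
4 | methyl (3S,4R)-4-hydroxy-3-(hydroxymethyl)-5-methylhexanoate | COC(=O)C[C@@H](CO)[C@H](O)C(C)C | intermediate
5 | (4S)-4-[(1R)-1-hydroxy-2-methylpropyl]oxolan-2-one | O=C1C[C@@H](CO1)[C@H](O)C(C)C | intermediate
6 | (4S)-4-[(1R)-2-methyl-1-(triethylsilyloxy)propyl]oxolan-2-one | O=C1C[C@@H](CO1)[C@H](O[Si](CC)(CC)CC)C(C)C | intermediate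
7 | (3S,4S)-3-allyl-4-[(1R)-2-methyl-1-(triethylsilyloxy)propyl]oxolan-2-one | O=C1OC[C@@H]([C@H](O[Si](CC)(CC)CC)C(C)C)[C@@H]1CC=C | intermediate
8 | (3R,4S)-3-allyl-3-methyl-4-[(1R)-2-methyl-1-(triethylsilyloxy)propyl]oxolan-2-one | O=C1OC[C@@H]([C@H](O[Si](CC)(CC)CC)C(C)C)[C@@]1(C)CC=C | intermediate
9 | (3R,4S,5R)-3-allyl-4-(hydroxymethyl)-3,6-dimethyl-5-(triethylsilyloxy)heptan-2-one | CC(=O)[C@](C)(CC=C)[C@@H](CO)[C@H](O[Si](CC)(CC)CC)C(C)C | intermediate
10 | (2R,3R)-3-acetyl-3-methyl-2-[(1R)-2-methyl-1-(triethylsilyloxy)propyl]hex-5-enal | CC(=O)[C@](C)(CC=C)[C@@H](C=O)[C@H](O[Si](CC)(CC)CC)C(C)C | intermediate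
11 | (3R,4S,5S)-3-allyl-5-hydroxy-3,7-dimethyl-4-[(1R)-2-methyl-1-(triethylsilyloxy)propyl]oct-7-en-2-one | CC(=O)[C@](C)(CC=C)[C@@H]([C@@H](O)CC(C)=C)[C@H](O[Si](CC)(CC)CC)C(C)C | intermediate
12 | 4-hydroxybenzoic acid | O=C(O)c1ccc(O)cc1 | starting material
13 | tert-butyldimethylsilyl 4-(tert-butyldimethylsilyloxy)benzoate | CC(C)(C)[Si](C)(C)OC(=O)c1ccc(O[Si](C)(C)C(C)(C)C)cc1 | intermediate
14 | 4-(tert-butyldimethylsilyloxy)benzoic acid | O=C(O)c1ccc(O[Si](C)(C)C(C)(C)C)cc1 | intermediate
15 | 4-(tert-butyldimethylsilyloxy)benzoyl chloride | O=C(Cl)c1ccc(O[Si](C)(C)C(C)(C)C)cc1 | intermediate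
16 | (4S,5S,6R)-6-acetyl-2,6-dimethyl-5-[(1R)-2-methyl-1-(triethylsilyloxy)propyl]nona-1,8-dien-4-yl 4-(tert-butyldimethylsilyloxy)benzoate | CC(=O)[C@](C)(CC=C)[C@@H]([C@@H](OC(=O)c1ccc(O[Si](C)(C)C(C)(C)C)cc1)CC(C)=C)[C@H](O[Si](CC)(CC)CC)C(C)C | intermediate
17 | (1S,6R,7S)-6-acetyl-3,6-dimethyl-7-[(1R)-2-methyl-1-(triethylsilyloxy)propyl]cyclohept-3-en-1-yl 4-(tert-butyldimethylsilyloxy)benzoate | CC(=O)[C@]1(C)CC=C(C)C[C@H](OC(=O)c2ccc(O[Si](C)(C)C(C)(C)C)cc2)[C@H]1[C@H](O[Si](CC)(CC)CC)C(C)C | intermediate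
18 | (1S,6R,7S)-3,6-dimethyl-7-[(1R)-2-methyl-1-(triethylsilyloxy)propyl]-6-(4,4,4-trifluoro-3-oxobutanoyl)cyclohept-3-en-1-yl 4-(tert-butyldimethylsilyloxy)benzoate | O=C(CC(=O)C(F)(F)F)[C@]1(C)CC=C(C)C[C@H](OC(=O)c2ccc(O[Si](C)(C)C(C)(C)C)cc2)[C@H]1[C@H](O[Si](CC)(CC)CC)C(C)C | intermediate
19 | (1S,6R,7S)-6-(2-diazoacetyl)-3,6-dimethyl-7-[(1R)-2-methyl-1-(triethylsilyloxy)propyl]cyclohept-3-en-1-yl 4-(tert-butyldimethylsilyloxy)benzoate | [N-]=[N+]=CC(=O)[C@]1(C)CC=C(C)C[C@H](OC(=O)c2ccc(O[Si](C)(C)C(C)(C)C)cc2)[C@H]1[C@H](O[Si](CC)(CC)CC)C(C)C | intermediate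
20 | (3R,3aS,4S,8aR)-6,8a-dimethyl-1-oxo-3-(propan-2-yl)-3-(triethylsilyloxy)-1,2,3,3a,4,5,8,8a-octahydroazulen-4-yl 4-(tert-butyldimethylsilyloxy)benzoate | O=C1C[C@@](O[Si](CC)(CC)CC)(C(C)C)[C@@H]2[C@@H](OC(=O)c3ccc(O[Si](C)(C)C(C)(C)C)cc3)CC(C)=CC[C@@]12C | intermediate
21 | (3R,3aS,4S,8aR)-3-hydroxy-6,8a-dimethyl-1-oxo-3-(propan-2-yl)-1,2,3,3a,4,5,8,8a-octahydroazulen-4-yl 4-(tert-butyldimethylsilyloxy)benzoate | O=C1C[C@@](O)(C(C)C)[C@@H]2[C@@H](OC(=O)c3ccc(O[Si](C)(C)C(C)(C)C)cc3)CC(C)=CC[C@@]12C | intermediate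
22 | (1S,3R,3aS,4S,8aR)-1,3-dihydroxy-6,8a-dimethyl-3-(propan-2-yl)-1,2,3,3a,4,5,8,8a-octahydroazulen-4-yl 4-(tert-butyldimethylsilyloxy)benzoate | O[C@H]1C[C@@](O)(C(C)C)[C@@H]2[C@@H](OC(=O)c3ccc(O[Si](C)(C)C(C)(C)C)cc3)CC(C)=CC[C@@]12C | intermediate
23 | (1S,3R,3aS,4S,8aR)-1-acetoxy-3-hydroxy-6,8a-dimethyl-3-(propan-2-yl)-1,2,3,3a,4,5,8,8a-octahydroazulen-4-yl 4-(tert-butyldimethylsilyloxy)benzoate | CC(=O)O[C@H]1C[C@@](O)(C(C)C)[C@@H]2[C@@H](OC(=O)c3ccc(O[Si](C)(C)C(C)(C)C)cc3)CC(C)=CC[C@@]12C | intermediate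
24 | (1S,3R,3aS,4S,8aR)-1-acetoxy-3-hydroxy-6,8a-dimethyl-3-(propan-2-yl)-1,2,3,3a,4,5,8,8a-octahydroazulen-4-yl 4-hydroxybenzoate | CC(=O)O[C@H]1C[C@@](O)(C(C)C)[C@@H]2[C@@H](OC(=O)c3ccc(O)cc3)CC(C)=CC[C@@]12C | target

**Step count**
Total: 16 steps. Longest linear sequence: 15 steps (steps 1–7 and 9–16); step 8 is a one-step side branch.

**Steps most likely to fail**

Step 12. The carbene may be diverted from C–H insertion by addition to the C7=C8 double bond (the alkene is homoallylic to the acyl carbon) or by attack of the silyl ether oxygen. The fallback sets out from 17 and comes back at 21. The triethylsilyl ether of 17 is cleaved (camphorsulfonic acid, MeOH) to the secondary alcohol (1S,6R,7R)-6-acetyl-7-[(1R)-1-hydroxy-2-methylpropyl]-3,6-dimethylcyclohept-3-en-1-yl 4-(tert-butyldimethylsilyloxy)benzoate F1. This is oxidised with Dess–Martin periodinane to the 1,4-diketone (1S,6R,7S)-6-acetyl-3,6-dimethyl-7-(2-methylpropanoyl)cyclohept-3-en-1-yl 4-(tert-butyldimethylsilyloxy)benzoate F2. Kinetic deprotonation of the acetyl methyl group (LiN(iPr)2, THF, −78 °C) and intramolecular aldol addition to the isobutyryl carbonyl then close the same C2–C3 bond and give the β-hydroxy ketone 21 directly. In this variant C3 is set by the facial preference of the aldol closure and not by retention, so its configuration would have to be checked.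

Step 7. Addition to the doubly branched aldehyde may be slow and facial control incomplete, so that both C5 epimers form. The fallback sets out from 10 and comes back at 11. A small achiral reagent under substrate (Felkin–Anh) control is used (2-methylallyl bromide, indium powder, THF/H2O, Barbier conditions), which gives 11 together with its C5 epimer (3R,4S,5R)-3-allyl-5-hydroxy-3,7-dimethyl-4-[(1R)-2-methyl-1-(triethylsilyloxy)propyl]oct-7-en-2-one F3. After separation, F3 is inverted by a Mitsunobu reaction (4-nitrobenzoic acid, PPh3, diisopropyl azodicarboxylate) to (4S,5S,6R)-6-acetyl-2,6-dimethyl-5-[(1R)-2-methyl-1-(triethylsilyloxy)propyl]nona-1,8-dien-4-yl 4-nitrobenzoate F4. Methanolysis (K2CO3, MeOH) then returns 11, so both epimers converge.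

Step 5. The methyl nucleophile may add twice, or conversion at the hindered lactone carbonyl may stall. The fallback sets out from 8 and comes back at 10. The lactone is reduced with iBu2AlH (CH2Cl2, −78 °C) to the lactol (3R,4S)-3-allyl-3-methyl-4-[(1R)-2-methyl-1-(triethylsilyloxy)propyl]oxolan-2-ol F5. Its open aldehyde form takes up MeMgBr (THF, 0 °C) to give the diol (3R,4S,5R)-3-allyl-4-(hydroxymethyl)-3,6-dimethyl-5-(triethylsilyloxy)heptan-2-ol F6 as a mixture at the new carbinol carbon. Oxidation of both hydroxyls with Dess–Martin periodinane gives the keto aldehyde 10.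

**Further compounds**
F1 | step 12 | (1S,6R,7R)-6-acetyl-7-[(1R)-1-hydroxy-2-methylpropyl]-3,6-dimethylcyclohept-3-en-1-yl 4-(tert-butyldimethylsilyloxy)benzoate | CC(=O)[C@]1(C)CC=C(C)C[C@H](OC(=O)c2ccc(O[Si](C)(C)C(C)(C)C)cc2)[C@H]1[C@H](O)C(C)C
F2 | step 12 | (1S,6R,7S)-6-acetyl-3,6-dimethyl-7-(2-methylpropanoyl)cyclohept-3-en-1-yl 4-(tert-butyldimethylsilyloxy)benzoate | CC(=O)[C@]1(C)CC=C(C)C[C@H](OC(=O)c2ccc(O[Si](C)(C)C(C)(C)C)cc2)[C@H]1C(=O)C(C)C
F3 | step 7 | (3R,4S,5R)-3-allyl-5-hydroxy-3,7-dimethyl-4-[(1R)-2-methyl-1-(triethylsilyloxy)propyl]oct-7-en-2-one | CC(=O)[C@](C)(CC=C)[C@@H]([C@H](O)CC(C)=C)[C@H](O[Si](CC)(CC)CC)C(C)C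
F4 | step 7 | (4S,5S,6R)-6-acetyl-2,6-dimethyl-5-[(1R)-2-methyl-1-(triethylsilyloxy)propyl]nona-1,8-dien-4-yl 4-nitrobenzoate | CC(=O)[C@](C)(CC=C)[C@@H]([C@@H](OC(=O)c1ccc(cc1)[N+](=O)[O-])CC(C)=C)[C@H](O[Si](CC)(CC)CC)C(C)C
F5 | step 5 | (3R,4S)-3-allyl-3-methyl-4-[(1R)-2-methyl-1-(triethylsilyloxy)propyl]oxolan-2-ol (anomer mixture) | OC1OC[C@@H]([C@H](O[Si](CC)(CC)CC)C(C)C)[C@@]1(C)CC=C
F6 | step 5 | (3R,4S,5R)-3-allyl-4-(hydroxymethyl)-3,6-dimethyl-5-(triethylsilyloxy)heptan-2-ol (mixture at C2) | CC(O)[C@](C)(CC=C)[C@@H](CO)[C@H](O[Si](CC)(CC)CC)C(C)C
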